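The eudesmane is cut at C1–C10 and C4–C5: ring B with the C7 stereocentre, the C5 carbonyl carbon and the C10 methyl is (+)-dihydrocarvone, and ring A with the C4 methyl comes from ethyl vinyl ketone. One auxiliary-controlled Robinson annulation of the (R)-1-phenylethylamine ketimine of dihydrocarvone closes ring A, sets the C10 quaternary centre cis to the C7 side chain and gives (+)-α-cyperone, whose enone later delivers the trans ring fusion and the 4α-oxygen. The magnolol half is attached by O-arylation of the C4 alkoxide with a symmetrical dibromo cyclic diaryliodonium salt; hydration, iodide-to-phenol exchange and double allylation finish the synthesis.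

Key step: step 2

Remark: eudesmane numbering is used for all bicyclic compounds (α = face opposite the C10 methyl). Commercial (+)-dihydrocarvone is assumed to be (5R) material; its C2 epimer content does not matter, because that carbon (the future C10) is planarised in step 2.

**Step 1**
Reactants: 1 (+)-dihydrocarvone
Product: 2 N-[(R)-1-phenylethyl] ketimine of dihydrocarvone
Conditions: (R)-(+)-1-phenylethylamine (1.1 equiv), p-TsOH·H2O (1 mol %), toluene, reflux, Dean–Stark
Reagents that add atoms: (R)-1-phenylethylamine, C[C@@H](N)c1ccccc1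
Why: Acid-catalysed ketimine condensation driven by azeotropic removal of water; no stereocentre is set, C7 is untouched and the α-methyl carbon may be any epimer mixture.

**Step 2**
Reactants: 2 ketimine; 3 ethyl vinyl ketone
Product: 7 (+)-α-cyperone, via Michael adduct imine 4 (not isolated), via diketone 5 (not isolated), via ketol 6 (not isolated)
Conditions: 3 (1.3 equiv), THF, 40 °C, 3 d; then 10 % aq AcOH, rt; then crude in MeOH, NaOMe (0.3 equiv), rt → 50 °C
Reagents that add atoms: none
Why: Imine 2 equilibrates with its more substituted secondary enamine, whose C10 adds to the enone in a compact aza-ene-like transition state with N–H transfer to the enone α-carbon (C1–C10 bond, adduct 4), and aqueous acid then releases diketone 5 and the auxiliary. Methoxide forms the ethyl-ketone enolate, C4 attacks the C5 carbonyl (ketol 6) and E1cB loss of water gives the C4=C5 enone; the closest known type is the deracemising Michael addition of chiral ketimines followed by Robinson annulation. Ring A closes by a 6-(enolendo)-exo-trig aldol addition. The new stereocentre C10 is set by the auxiliary: in the reactive enamine conformer the phenyl group of the (R)-amine screens the β-face, so the enone should arrive on the α-face and the methyl should end β, cis to the C7 isopropenyl group, against the ring's own preference for the 10-epimer. Regioselectivity for C10 over C6 is needed and is secured by the preference for the tetrasubstituted enamine tautomer and the internal proton transfer, while in the aldol step only the C4-to-C5 closure leads to a six-membered conjugated enone and dehydration makes it irreversible. C7 is remote from every enolisable position and is carried through unchanged.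

**Step 3**
Reactants: 7 (+)-α-cyperone
Product: 9 3-(trimethylsilyloxy)-5α-eudesma-3,11-diene, via lithium enolate 8 (not isolated)
Conditions: Li (2.1 equiv), t-BuOH (1.0 equiv), NH3(l)/THF, −78 °C; evaporate NH3; TMSCl (2.5 equiv), Et3N, THF, −78 → 0 °C
Reagents that add atoms: chlorotrimethylsilane, C[Si](C)(C)Cl
Why: Dissolving-metal enone reduction in which the C5 carbanion is protonated axially on the α-face, setting the trans ring fusion (5α-H), followed by O-silylation of the regiodefined C3–C4 lithium enolate before it can equilibrate (reductive enolate trapping); the isolated isopropenyl group is inert to lithium in ammonia.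

**Step 4**
Reactants: 9 silyl enol ether
Product: 12 4α-hydroxy-5α-eudesm-11-en-3-one (4β-methyl), via silyloxy epoxide 10 (not isolated), via silyloxy ketone 11 (not isolated)
Conditions: mCPBA (1.05 equiv), CH2Cl2, −20 → 0 °C; then 1 M HCl, THF, 0 °C
Reagents that add atoms: mCPBA, OOC(=O)c1cccc(Cl)c1
Why: Rubottom oxidation in which the electron-rich tetrasubstituted silyl enol ether is epoxidised far faster than the 1,1-disubstituted isopropenyl alkene, the peracid approaching the face opposite the axial 10β-methyl so that the new C4–O bond is α and the C4 methyl β; epoxide opening with 1,4-silyl shift and mild acid hydrolysis give the ketol.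

**Step 5**
Reactants: 12 ketol
Product: 13 tosylhydrazone of 12
Conditions: TsNHNH2 (1.3 equiv), MeOH, 50 °C
Reagents that add atoms: p-toluenesulfonyl hydrazide, Cc1ccc(cc1)S(=O)(=O)NN
Why: Hydrazone condensation at the C3 ketone under near-neutral conditions; C4 is quaternary, so no α-stereocentre can epimerise and the tertiary ketol is not exposed to strong acid or base.

**Step 6**
Reactants: 13 tosylhydrazone
Product: 16 5α-eudesm-11-en-4α-ol (selin-11-en-4α-ol), via tosylhydrazine 14 (not isolated), via diazene 15 (not isolated)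
Conditions: catecholborane (3 equiv), CHCl3, 0 °C → rt; then NaOAc·3H2O, 60 °C
Reagents that add atoms: none
Why: Caglioti-type tosylhydrazone reduction in which catecholborane adds hydride to C=N, acetate expels sulfinate to give the monoalkyl diazene and loss of N2 leaves C3 as CH2; the C4–O bond is never broken and the unactivated alkene is not hydroborated at this temperature.

**Step 7**
Reactants: 17 4-bromo-2-iodoaniline; 18 3-bromophenylboronic acid
Product: 19 3′,5-dibromo-[1,1′-biphenyl]-2-amine
Conditions: Pd(PPh3)4 (3 mol %), Na2CO3, DME/H2O, 80 °C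
Reagents that add atoms: none
Why: Suzuki–Miyaura coupling, chemoselective because oxidative addition to the C–I bond is much faster than to either C–Br bond; the free aniline is tolerated.

**Step 8**
Reactants: 19 aminobiphenyl
Product: 21 3′,5-dibromo-2-iodo-1,1′-biphenyl, via diazonium chloride 20 (not isolated)
Conditions: NaNO2, aq HCl, MeCN, 0 °C; then KI, 0 °C → rt
Reagents that add atoms: potassium iodide, [K+].[I-]
Why: Diazotisation followed by Sandmeyer-type iodide substitution, which needs no copper and leaves both aryl bromides in place.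

**Step 9**
Reactants: 21 iodobiphenyl
Product: 23 2,8-dibromodibenzo[b,d]iodol-5-ium triflate, via hydroxy(triflyloxy)iodane 22 (not isolated)
Conditions: mCPBA (1.3 equiv), TfOH (3 equiv), CH2Cl2, 0 °C → rt
Reagents that add atoms: triflic acid, OS(=O)(=O)C(F)(F)F
Why: One-pot oxidation of the aryl iodide to iodine(III) and intramolecular electrophilic aromatic substitution (the standard synthesis of dibenzoiodolium triflates); closure should occur para to the 3′-bromine at the unhindered ortho position, giving the symmetrical 2,8-dibromo salt.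

**Step 10**
Reactants: 16 5α-eudesm-11-en-4α-ol; 23 iodolium triflate
Product: 26 4α-[(5,5′-dibromo-2′-iodobiphenyl-2-yl)oxy]-5α-eudesm-11-ene, via sodium alkoxide 24 (not isolated), via alkoxyiodane 25 (not isolated)
Conditions: NaH (1.2 equiv), THF, 0 → 40 °C; then 23 (1.2 equiv), THF, rt → 50 °C
Reagents that add atoms: none
Why: Metal-free O-arylation of a tertiary alkoxide by a diaryl-λ3-iodane, in which ligand exchange at iodine and ligand coupling form the aryl C–O bond and open the iodole ring; the iodine stays as the ortho′ iodide, the C4–O bond is untouched (configuration retained) and the symmetry of 23 allows only one product.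

**Step 11**
Reactants: 26 aryl ether
Product: 27 4α-[(5,5′-dibromo-2′-iodobiphenyl-2-yl)oxy]-5α-eudesman-11-ol
Conditions: Co(acac)2 (20 mol %), PhSiH3 (2.5 equiv), O2 (1 atm), THF, rt
Reagents that add atoms: dioxygen, O=O
Why: Mukaiyama hydration, in which cobalt-hydride hydrogen-atom transfer to the 1,1-disubstituted alkene gives the tertiary C11 radical that is trapped by O2 and reduced to the Markovnikov alcohol; aryl halides and the ether are inert, and the step precedes allylation because allyl groups would be hydrated too.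

**Step 12**
Reactants: 27 iodo alcohol
Product: 30 5,5′-dibromo-2′-[(11-hydroxy-5α-eudesman-4α-yl)oxy]biphenyl-2-ol, via aryl Grignard 28 (not isolated), via arylboronate 29 (not isolated)
Conditions: i-PrMgCl·LiCl (2.2 equiv), THF, −20 °C; B(OMe)3, −20 °C → rt; then 30 % H2O2, aq NaOH, 0 °C; sat. NH4Cl work-up
Reagents that add atoms: hydrogen peroxide, OO
Why: Iodine–magnesium exchange with the turbo-Grignard reagent is much faster at C–I than at C–Br (the first equivalent only deprotonates the C11 hydroxyl), and borylation followed by oxidative boron-to-oxygen aryl migration places the phenol oxygen on the former iodine-bearing carbon.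

**Step 13**
Reactants: 30 dibromo phenol
Product: 33 eudesmagnolol, via ether-ring bromide 31 (not isolated), via phenol-ring bromide 32 (not isolated)
Conditions: allylSnBu3 (3 equiv), Pd(PPh3)4 (10 mol %), DMF, 90 °C
Reagents that add atoms: allyltributylstannane, C=CC[Sn](CCCC)(CCCC)CCCC
Why: Twofold Migita–Kosugi–Stille coupling of both aryl bromides with the allylstannane under neutral conditions, which tolerate the free phenol, the tertiary alcohol and the acid-labile tertiary alkyl aryl ether.

**Compound list**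

1 | (+)-dihydrocarvone, (2R,5R)-2-methyl-5-(prop-1-en-2-yl)cyclohexanone | C[C@@H]1CC[C@@H](C(C)=C)CC1=O | starting material
2 | N-[(R)-1-phenylethyl] ketimine of 1 | C[C@@H]1CC[C@@H](C(C)=C)CC1=N[C@H](C)c1ccccc1 | intermediate
3 | ethyl vinyl ketone (pent-1-en-3-one) | CCC(=O)C=C | starting material
4 | (R)-1-phenylethyl ketimine of (2S,5R)-2-methyl-2-(3-oxopentyl)-5-(prop-1-en-2-yl)cyclohexanone | CCC(=O)CC[C@]1(C)CC[C@@H](C(C)=C)CC1=N[C@H](C)c1ccccc1 | intermediate
5 | (2S,5R)-2-methyl-2-(3-oxopentyl)-5-(prop-1-en-2-yl)cyclohexanone | CCC(=O)CC[C@]1(C)CC[C@@H](C(C)=C)CC1=O | intermediate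
6 | 5-hydroxyeudesm-11-en-3-one (10β-methyl, 7β-isopropenyl; C4/C5 epimers) | CC1C(=O)CC[C@]2(C)CC[C@@H](C(C)=C)CC12O | intermediate
7 | (+)-α-cyperone, (4aS,7R)-eudesma-4,11-dien-3-one (10β-methyl, 7β-isopropenyl) | CC1=C2C[C@H](C(C)=C)CC[C@@]2(C)CCC1=O | intermediate
8 | lithium 5α-eudesma-3,11-dien-3-olate (trans-fused) | CC1=C([O-])CC[C@]2(C)CC[C@@H](C(C)=C)C[C@H]21.[Li+] | intermediate
9 | 3-(trimethylsilyloxy)-5α-eudesma-3,11-diene | CC1=C(O[Si](C)(C)C)CC[C@]2(C)CC[C@@H](C(C)=C)C[C@H]21 | intermediate
10 | 3α,4α-epoxy-3β-(trimethylsilyloxy)-5α-eudesm-11-ene | C[C@@]12O[C@]1(O[Si](C)(C)C)CC[C@]3(C)CC[C@@H](C(C)=C)C[C@H]32 | intermediate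
11 | 4α-(trimethylsilyloxy)-5α-eudesm-11-en-3-one (4β-methyl) | C[Si](C)(C)O[C@]1(C)C(=O)CC[C@]2(C)CC[C@@H](C(C)=C)C[C@H]21 | intermediate
12 | 4α-hydroxy-5α-eudesm-11-en-3-one (4β-methyl) | O[C@]1(C)C(=O)CC[C@]2(C)CC[C@@H](C(C)=C)C[C@H]21 | intermediate
13 | C3 tosylhydrazone of 12 | O[C@]1(C)C(=NNS(=O)(=O)c2ccc(C)cc2)CC[C@]2(C)CC[C@@H](C(C)=C)C[C@H]21 | intermediate
14 | 3-(2-tosylhydrazinyl)-5α-eudesm-11-en-4α-ol (C3 epimers; boron-bound in the flask, drawn as the free N–H, O–H form) | O[C@]1(C)C(NNS(=O)(=O)c2ccc(C)cc2)CC[C@]2(C)CC[C@@H](C(C)=C)C[C@H]21 | intermediate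
15 | 3-diazenyl-5α-eudesm-11-en-4α-ol | O[C@]1(C)C(N=N)CC[C@]2(C)CC[C@@H](C(C)=C)C[C@H]21 | intermediate
16 | 5α-eudesm-11-en-4α-ol (selin-11-en-4α-ol; 4β-methyl, 10β-methyl, 7β-isopropenyl) | O[C@]1(C)CCC[C@]2(C)CC[C@@H](C(C)=C)C[C@H]21 | intermediate
17 | 4-bromo-2-iodoaniline | Nc1ccc(Br)cc1I | starting material
18 | 3-bromophenylboronic acid | OB(O)c1cccc(Br)c1 | starting material
19 | 3′,5-dibromo-[1,1′-biphenyl]-2-amine | Nc1ccc(Br)cc1-c1cccc(Br)c1 | intermediate
20 | 3′,5-dibromobiphenyl-2-diazonium chloride | N#[N+]c1ccc(Br)cc1-c1cccc(Br)c1.[Cl-] | intermediate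
21 | 3′,5-dibromo-2-iodo-1,1′-biphenyl | Ic1ccc(Br)cc1-c1cccc(Br)c1 | intermediate
22 | [hydroxy(triflyloxy)iodo]arene derived from 21 | OI(OS(=O)(=O)C(F)(F)F)c1ccc(Br)cc1-c1cccc(Br)c1 | intermediate
23 | 2,8-dibromodibenzo[b,d]iodol-5-ium triflate | Brc1ccc2[I+]c3ccc(Br)cc3-c2c1.[O-]S(=O)(=O)C(F)(F)F | intermediate
24 | sodium 5α-eudesm-11-en-4α-olate | [Na+].[O-][C@]1(C)CCC[C@]2(C)CC[C@@H](C(C)=C)C[C@H]21 | intermediate
25 | 2,8-dibromo-5-(5α-eudesm-11-en-4α-yloxy)-5H-dibenzo[b,d]iodole | Brc1ccc2c(c1)-c1cc(Br)ccc1I2O[C@]1(C)CCC[C@]3(C)CC[C@@H](C(C)=C)C[C@H]31 | intermediate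
26 | 4α-[(5,5′-dibromo-2′-iodobiphenyl-2-yl)oxy]-5α-eudesm-11-ene | Brc1ccc(O[C@]2(C)CCC[C@]3(C)CC[C@@H](C(C)=C)C[C@H]32)c(-c2cc(Br)ccc2I)c1 | intermediate
27 | 4α-[(5,5′-dibromo-2′-iodobiphenyl-2-yl)oxy]-5α-eudesman-11-ol | Brc1ccc(O[C@]2(C)CCC[C@]3(C)CC[C@@H](C(C)(C)O)C[C@H]32)c(-c2cc(Br)ccc2I)c1 | intermediate
28 | 2′-(chloromagnesio) derivative of 27, C11 chloromagnesium alkoxide | Brc1ccc(O[C@]2(C)CCC[C@]3(C)CC[C@@H](C(C)(C)O[Mg]Cl)C[C@H]32)c(-c2cc(Br)ccc2[Mg]Cl)c1 | intermediate
29 | 2′-(dimethoxyboryl) analogue of 28, C11 chloromagnesium alkoxide | Brc1ccc(O[C@]2(C)CCC[C@]3(C)CC[C@@H](C(C)(C)O[Mg]Cl)C[C@H]32)c(-c2cc(Br)ccc2B(OC)OC)c1 | intermediate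
30 | 5,5′-dibromo-2′-[(11-hydroxy-5α-eudesman-4α-yl)oxy]biphenyl-2-ol | Brc1ccc(O[C@]2(C)CCC[C@]3(C)CC[C@@H](C(C)(C)O)C[C@H]32)c(-c2cc(Br)ccc2O)c1 | intermediate
31 | mono-coupled compound, allyl on the phenol ring, bromine left on the ether ring | Brc1ccc(O[C@]2(C)CCC[C@]3(C)CC[C@@H](C(C)(C)O)C[C@H]32)c(-c2cc(CC=C)ccc2O)c1 | intermediate
32 | mono-coupled compound, allyl on the ether ring, bromine left on the phenol ring | C=CCc1ccc(O[C@]2(C)CCC[C@]3(C)CC[C@@H](C(C)(C)O)C[C@H]32)c(-c2cc(Br)ccc2O)c1 | intermediate
33 | eudesmagnolol (magnolol mono-ether at C4α of 5α-eudesmane-4α,11-diol; 4β-methyl, 10β-methyl, 7β-hydroxyisopropyl) | C=CCc1ccc(O)c(-c2cc(CC=C)ccc2O[C@]2(C)CCC[C@]3(C)CC[C@@H](C(C)(C)O)C[C@H]32)c1 | target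

**Step count**

Total steps: 13. Longest linear sequence: 10 steps (steps 1–6 and 10–13); the iodolium salt is made in a three-step side branch (steps 7–9).

**Steps most likely to fail**

1. Step 10. The hindered C4 alkoxide may act as a base toward the strained iodolium salt (aryne formation) or the ligand coupling may be too slow, so that little ether forms. Fallback: the ether is made by SNAr and the biaryl afterwards. The route sets out from 16, whose potassium alkoxide (KH, THF) is arylated with 4-bromo-1-fluoro-2-nitrobenzene to give 4α-(4-bromo-2-nitrophenoxy)-5α-eudesm-11-ene F1. Reduction with Fe/NH4Cl gives the aniline 4α-(2-amino-4-bromophenoxy)-5α-eudesm-11-ene F2, and non-aqueous Sandmeyer iodination (t-BuONO, I2, MeCN) gives 4α-(4-bromo-2-iodophenoxy)-5α-eudesm-11-ene F3. Mukaiyama hydration as in step 11 gives 4α-(4-bromo-2-iodophenoxy)-5α-eudesman-11-ol F4. Iodide-selective Suzuki–Miyaura coupling with (5-bromo-2-hydroxyphenyl)boronic acid (Pd(PPh3)4, K2CO3, dioxane/H2O) comes back to the route at 30.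

2. Step 6. The C3 diazene may fragment with loss of the neighbouring C4 oxygen (elimination toward the Δ3 olefin), or the hindered hydrazone may resist hydride addition. Fallback: the C3 oxygen is removed before C4 is oxygenated. The route sets out from 7; lithium–ammonia reduction as in step 3, with enolate 8 trapped by PhNTf2, gives 5α-eudesma-3,11-dien-3-yl triflate F5. Palladium-catalysed formate reduction (Pd(OAc)2, PPh3, HCO2H, Et3N, DMF) gives 5α-eudesma-3,11-diene F6. One equivalent of mCPBA at −20 °C should epoxidise the trisubstituted ring alkene on the α-face to 3α,4α-epoxy-5α-eudesm-11-ene F7. LiAlH4 in THF opens the epoxide at the secondary C3 and comes back to the route at 16.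

3. Step 2. Facial selectivity at C10 may be poor if auxiliary control does not dominate the ring's bias toward the 10-epimer, and the slow Michael addition competes with enone polymerisation. Fallback: a cyclopropane on the β-face directs the same annulation. The route sets out from 1; HCl addition to the isopropenyl group gives (2R,5R)-5-(2-chloropropan-2-yl)-2-methylcyclohexanone F8, and KOH in MeOH closes the cyclopropane to 2-carone F9. Base-mediated Robinson annulation with 3 (KOH, EtOH) should enter anti to the gem-dimethylcyclopropane at the only freely enolisable α-carbon and give the cyclopropane-fused enone 6β,11-cycloeudesm-4-en-3-one F10. HCl in AcOH opens the cyclopropane to 11-chloroeudesm-4-en-3-one F11, and dehydrochlorination (NaOAc, AcOH, reflux) comes back to the route at 7.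

**Further compounds**

F1 | step 10 | 4α-(4-bromo-2-nitrophenoxy)-5α-eudesm-11-ene | [O-][N+](=O)c1cc(Br)ccc1O[C@]1(C)CCC[C@]2(C)CC[C@@H](C(C)=C)C[C@H]21
F2 | step 10 | 4α-(2-amino-4-bromophenoxy)-5α-eudesm-11-ene | Nc1cc(Br)ccc1O[C@]1(C)CCC[C@]2(C)CC[C@@H](C(C)=C)C[C@H]21
F3 | step 10 | 4α-(4-bromo-2-iodophenoxy)-5α-eudesm-11-ene | Ic1cc(Br)ccc1O[C@]1(C)CCC[C@]2(C)CC[C@@H](C(C)=C)C[C@H]21
F4 | step 10 | 4α-(4-bromo-2-iodophenoxy)-5α-eudesman-11-ol | Ic1cc(Br)ccc1O[C@]1(C)CCC[C@]2(C)CC[C@@H](C(C)(C)O)C[C@H]21
F5 | step 6 | 5α-eudesma-3,11-dien-3-yl triflate | CC1=C(OS(=O)(=O)C(F)(F)F)CC[C@]2(C)CC[C@@H](C(C)=C)C[C@H]21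
F6 | step 6 | 5α-eudesma-3,11-diene (α-selinene) | CC1=CCC[C@]2(C)CC[C@@H](C(C)=C)C[C@H]21
F7 | step 6 | 3α,4α-epoxy-5α-eudesm-11-ene | C[C@@]12O[C@@H]1CC[C@]3(C)CC[C@@H](C(C)=C)C[C@H]32
F8 | step 2 | (2R,5R)-5-(2-chloropropan-2-yl)-2-methylcyclohexanone | C[C@@H]1CC[C@@H](C(C)(C)Cl)CC1=O
F9 | step 2 | 2-carone, 3,7,7-trimethylbicyclo[4.1.0]heptan-2-one (cyclopropane on the β-face; epimerisable C3 methyl left undefined) | CC1CC[C@@H]2[C@H](C1=O)C2(C)C
F10 | step 2 | 6β,11-cycloeudesm-4-en-3-one (10β-methyl, gem-dimethylcyclopropane on the β-face) | CC1=C2[C@H]3[C@@H](CC[C@@]2(C)CCC1=O)C3(C)C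
F11 | step 2 | 11-chloroeudesm-4-en-3-one (10β-methyl, 7β-side chain) | CC1=C2C[C@H](C(C)(C)Cl)CC[C@@]2(C)CCC1=O
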